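In a one-step world the side product is a plain fraction of the charge; here, follow it through two forks, one for the partner and one for the intermediate.

| flask | substrate | partner | time | remark |
|---|---|---|---|---|
| dawn | 21 mM | 18.9 mM | 2.0 min | everything together at the start |
| noon | 21 mM (fed, over 50 s) | 18.9 mM | 2.0 min | all else is in the flask from the start; the feed brings no volume worth counting |
| summer | 21 mM | 18.9 mM (fed, over 50 s) | 2.0 min | all else is in the flask from the start; the feed brings no volume worth counting |

    substrate + partner → intermediate + released group (k1 = 76.7 M⁻¹ s⁻¹)
    intermediate → target (k2 = 0.0182 s⁻¹)
    intermediate → side product (k3 = 0.0118 s⁻¹)
    2 partner → self-condensation product (k4 = 8.68 M⁻¹ s⁻¹)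

- a step written with two of one species runs at k times the square of its concentration and takes two of it each time
- run time (dawn): 2.0 min

- which flask leads in amount of side product, in percent of the substrate charged ("all alike" within 1.5 percentage points) (dawn / noon / summer / all alike)
- how much side product is there at the end, in percent of the substrate charged: dawn
- how much side product is there at the end, in percent of the substrate charged: noon
- how much side product is there at the end, in percent of the substrate charged: summer

Start by treating the fast step as over at once. In dawn the first step alone, with the partner as charged, gives the substrate a half-life of 0.48 s, while the intermediate lives 33.3 s, and this wide gap lets you treat the intermediate as born at the start. Now divide the side path's constant by the sum of both decay constants, which gives 39.3%; call this the branch share, the selectivity of the fork. Let the clock run: by this reckoning, at the end of dawn 2.73% of the intermediate born is undecayed. In summer, spread the births evenly over the feed, and 6.34% of the intermediate born is undecayed at the end. The partner is the limiting reagent, so first let every bit of it reach substrate. That gives 34.4% for dawn and 33.2% for summer.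

The weak link is that assumption, so reforge it. Weigh dawn's partner fork at the halfway point, where I reckon that self-condensation takes 15.6% of the partner, and my dawn figure falls to 29.1%. Early in summer's feed, feed and first step balance with the partner near 0.235 mM, far below its charge, so I keep my summer figure. In noon, self-condensation starts by taking partner at 6.20 mM s⁻¹ against a substrate feed of 0.420 mM s⁻¹; with the first rate far ahead, I expect noon far behind, and my reckoning gives it no number. I commit to summer.

The forecast also names summer, with 30% for dawn, 8% for noon and 31.8% for summer, saying of self-condensation in summer: “slow partner feed into excess substrate suppresses it”. Its dawn is higher than mine and its summer lower.

The simulation puts summer in the lead, with 30.0% for dawn, 9.94% for noon and 32.5% for summer.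

The released group, which counts intermediate born, ends at 18.6 mM in summer, 16.5 mM in dawn and 5.51 mM in noon, the same order as the side product. Multiply summer's count by the branch share and by the decayed part, and you get 32.7% of the charge. Now take the neighbour of summer charged with 11 mM of partner. Its partner ends at 0% of its own charge and its released group at 11.0 mM, so the same multiplication gives 19.2%. That flask holds 19.2% of side product, with 47.8% of the substrate left.

(All constants are made up.)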